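**Retrosynthetic overview**

1. The saturated CH2–CH2 bond between the exocyclic carbon on ring atom C6 and the allylic carbon of the side chain is cut. This gives the α‑peroxy aldehyde 12 (C10, all three stereocentres) and the allyl phosphonium salt 17 (C15). Forward, a Wittig union is followed in the same flask by diimide saturation, so both isomers of the new olefin converge on one product.
2. Enabling feature: C6 of the 1,2‑dioxane is a fully substituted peroxy carbon (ring O, CH3, ring C5, exocyclic C), so its formyl derivative cannot enolise or eliminate. The partner carbon is allylic to the E‑trisubstituted C=C, which stabilises the ylide. The temporary C=C is the only 1,2‑disubstituted olefin beside one tri‑ and one tetrasubstituted olefin, and the O–O bond is inert to diimide.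
3. The 1,2‑dioxane is the only ring formed (step 7). C6–O is made first by invertive perhydrolysis of a Sharpless epoxide (step 6); O–C3 follows by 6‑exo‑tet displacement of a mesylate (inversion) whose carbinol/methyl pair comes from a Brown syn‑crotylation. The cyclohexene ring is bought with dihydro‑β‑ionone.
4. Geranyl acetate supplies C3–C6, the C6 methyl group and a latent formyl group (its C1 is excised as formaldehyde); the crotyl vinyl group becomes CO2Me.
5. Salt 17 comes from dihydro‑β‑ionone by HWE olefination, DIBAL‑H reduction, PBr3 and PPh3.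

Key step: step 15

Remark on the chemistry: ring atoms are numbered O1–O2–C3–C4–C5–C6, with C3 carrying the propanoate. Commercial geranyl acetate is taken as the pure 2E isomer; its C1 is only a sacrificial handle.

**Step 1**
Reactants: 1 geranyl acetate [(2E)-3,7-dimethylocta-2,6-dien-1-yl acetate]
Product: 2 (2E)-3-methyl-6-oxohex-2-en-1-yl acetate
Conditions: O3 (1.0 equiv), pyridine, CH2Cl2, −78 °C; then Me2S
Reagents that add atoms: ozone, [O-][O+]=O
Why: Selective ozonolysis; the electron‑rich terminal trisubstituted olefin should react well before the olefin that is deactivated by the allylic acetate.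

**Step 2**
Reactants: 2 (2E)-3-methyl-6-oxohex-2-en-1-yl acetate
Product: 3 (2E,6R,7R)-6-hydroxy-3,7-dimethylnona-2,8-dien-1-yl acetate
Conditions: cis-2-butene, KOtBu, n-BuLi, THF, −78 → −45 °C; (−)-Ipc2BOMe, −78 °C; BF3·OEt2; then 2, −78 °C; aq NaOAc, 30% H2O2
Reagents that add atoms: (Z)-but-2-ene (delivered as its (−)-Ipc2B crotyl derivative), C/C=C\C
Why: Brown asymmetric crotylboration through a closed chair transition state; the Z‑crotyl geometry should give the syn methyl/hydroxyl pair and the (−)-Ipc2B ligands (from (+)-α-pinene) the (6R,7R) absolute sense.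

**Step 3**
Reactants: 3 (2E,6R,7R)-6-hydroxy-3,7-dimethylnona-2,8-dien-1-yl acetate
Product: 4 (2E,6R,7R)-6-(methanesulfonyloxy)-3,7-dimethylnona-2,8-dien-1-yl acetate
Conditions: MsCl, Et3N, CH2Cl2, 0 °C
Reagents that add atoms: methanesulfonyl chloride, CS(=O)(=O)Cl
Why: Standard O‑sulfonylation of a secondary alcohol, which leaves the carbinol configuration untouched and prepares C3 for later inversion.

**Step 4**
Reactants: 4 (2E,6R,7R)-6-(methanesulfonyloxy)-3,7-dimethylnona-2,8-dien-1-yl acetate
Product: 5 (3R,4R,7E)-9-hydroxy-3,7-dimethylnona-1,7-dien-4-yl methanesulfonate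
Conditions: K2CO3 (cat.), MeOH, 0 °C
Reagents that add atoms: none
Why: Zemplén‑type transesterification of the primary allylic acetate; a secondary mesylate should survive catalytic carbonate in cold methanol.

**Step 5**
Reactants: 5 (3R,4R,7E)-9-hydroxy-3,7-dimethylnona-1,7-dien-4-yl methanesulfonate
Product: 6 (3R,4R)-6-[(2S,3S)-3-(hydroxymethyl)-2-methyloxiran-2-yl]-3-methylhex-1-en-4-yl methanesulfonate
Conditions: Ti(OiPr)4 (cat.), L-(+)-diethyl tartrate (cat.), t-BuOOH, 4 Å MS, CH2Cl2, −20 °C
Reagents that add atoms: tert-butyl hydroperoxide, CC(C)(C)OO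
Why: Sharpless asymmetric epoxidation of a geraniol‑type E‑allylic alcohol; L‑(+)-tartrate should deliver the (2S,3S) epoxide by reagent control, and the isolated vinyl group is not an allylic alcohol and is left alone.

**Step 6**
Reactants: 6 (3R,4R)-6-[(2S,3S)-3-(hydroxymethyl)-2-methyloxiran-2-yl]-3-methylhex-1-en-4-yl methanesulfonate
Product: 7 (3R,4R,7R,8S)-7-hydroperoxy-8,9-dihydroxy-3,7-dimethylnon-1-en-4-yl methanesulfonate
Conditions: anhydrous H2O2 in Et2O (excess), phosphomolybdic acid (cat.), rt
Reagents that add atoms: hydrogen peroxide, OO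
Why: Acid‑catalysed perhydrolysis of an epoxide at its more substituted carbon; attack anti to the departing oxygen should set the tertiary C–OO centre by inversion of the Sharpless‑defined carbon.

**Step 7**
Reactants: 7 (3R,4R,7R,8S)-7-hydroperoxy-8,9-dihydroxy-3,7-dimethylnon-1-en-4-yl methanesulfonate
Product: 8 (1S)-1-{(3R,6S)-6-[(2R)-but-3-en-2-yl]-3-methyl-1,2-dioxan-3-yl}ethane-1,2-diol
Conditions: KOtBu (1.0 equiv), 18-crown-6, THF, 0 °C
Reagents that add atoms: none
Why: Intramolecular SN2 alkylation of a hydroperoxide (6‑exo‑tet); the more acidic OOH is deprotonated selectively and displaces the mesylate with inversion, turning the syn carbinol/methyl pair into the required anti O/methyl pair.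

**Step 8**
Reactants: 8 (1S)-1-{(3R,6S)-6-[(2R)-but-3-en-2-yl]-3-methyl-1,2-dioxan-3-yl}ethane-1,2-diol
Product: 10 (2S)-2-{(3S,6R)-6-[(1S)-1,2-dihydroxyethyl]-6-methyl-1,2-dioxan-3-yl}propanoic acid, via aldehyde 9 (not isolated)
Conditions: O3, MeCN–H2O (9:1), 0 °C; then NaClO2, NaH2PO4, rt
Reagents that add atoms: ozone, [O-][O+]=O; sodium chlorite, [Na+].[O-]Cl=O
Why: One‑pot ozonolysis in aqueous acetonitrile followed by Pinnick oxidation; dialkyl peroxides and alcohols tolerate both reagents, and the mildly acidic buffer should prevent epimerisation or β‑elimination of the aldehyde.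

**Step 9**
Reactants: 10 (2S)-2-{(3S,6R)-6-[(1S)-1,2-dihydroxyethyl]-6-methyl-1,2-dioxan-3-yl}propanoic acid
Product: 11 methyl (2S)-2-{(3S,6R)-6-[(1S)-1,2-dihydroxyethyl]-6-methyl-1,2-dioxan-3-yl}propanoate
Conditions: TMSCHN2, MeOH–toluene, 0 °C
Reagents that add atoms: (trimethylsilyl)diazomethane, C[Si](C)(C)C=[N+]=[N-]
Why: Neutral methyl esterification with a diazoalkane, which avoids any base that could open the β‑peroxy ester by retro‑oxa‑Michael reaction.

**Step 10**
Reactants: 11 methyl (2S)-2-{(3S,6R)-6-[(1S)-1,2-dihydroxyethyl]-6-methyl-1,2-dioxan-3-yl}propanoate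
Product: 12 methyl (2S)-2-[(3S,6R)-6-formyl-6-methyl-1,2-dioxan-3-yl]propanoate
Conditions: NaIO4, THF–H2O, 0 °C
Reagents that add atoms: none
Why: Malaprade glycol cleavage under neutral conditions unmasks the non‑enolisable α‑peroxy aldehyde without touching the O–O bond.

**Step 11**
Reactants: 13 dihydro-β-ionone [4-(2,6,6-trimethylcyclohex-1-en-1-yl)butan-2-one]
Product: 14 ethyl (2E)-3-methyl-5-(2,6,6-trimethylcyclohex-1-en-1-yl)pent-2-enoate
Conditions: (EtO)2P(O)CH2CO2Et, NaH, THF, 0 °C → reflux; chromatographic removal of the minor 2Z isomer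
Reagents that add atoms: triethyl phosphonoacetate, CCOC(=O)CP(=O)(OCC)OCC
Why: Horner–Wadsworth–Emmons olefination of a methyl ketone should favour the E‑trisubstituted enoate, and the minor Z isomer is separable at this stage.

**Step 12**
Reactants: 14 ethyl (2E)-3-methyl-5-(2,6,6-trimethylcyclohex-1-en-1-yl)pent-2-enoate
Product: 15 (2E)-3-methyl-5-(2,6,6-trimethylcyclohex-1-en-1-yl)pent-2-en-1-ol
Conditions: DIBAL-H, CH2Cl2, −78 °C; Rochelle salt work-up
Reagents that add atoms: none
Why: 1,2‑Reduction of an enoate by DIBAL‑H gives the allylic alcohol with the olefin geometry retained.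

**Step 13**
Reactants: 15 (2E)-3-methyl-5-(2,6,6-trimethylcyclohex-1-en-1-yl)pent-2-en-1-ol
Product: 16 2-[(3E)-5-bromo-3-methylpent-3-en-1-yl]-1,3,3-trimethylcyclohex-1-ene
Conditions: PBr3, Et2O, −10 °C
Reagents that add atoms: phosphorus tribromide, BrP(Br)Br
Why: Low‑temperature bromination of a primary allylic alcohol with PBr3 is the standard route to geranyl‑type bromides and should proceed without allylic transposition or E/Z scrambling.

**Step 14**
Reactants: 16 2-[(3E)-5-bromo-3-methylpent-3-en-1-yl]-1,3,3-trimethylcyclohex-1-ene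
Product: 17 [(2E)-3-methyl-5-(2,6,6-trimethylcyclohex-1-en-1-yl)pent-2-en-1-yl]triphenylphosphonium bromide
Conditions: PPh3, toluene, rt; salt triturated free of PPh3
Reagents that add atoms: triphenylphosphine, c1ccc(cc1)P(c1ccccc1)c1ccccc1
Why: SN2 quaternisation at the primary allylic carbon; removing all free phosphine matters because PPh3 would reduce the peroxide in the next step.

**Step 15**
Reactants: 12 methyl (2S)-2-[(3S,6R)-6-formyl-6-methyl-1,2-dioxan-3-yl]propanoate; 17 [(2E)-3-methyl-5-(2,6,6-trimethylcyclohex-1-en-1-yl)pent-2-en-1-yl]triphenylphosphonium bromide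
Product: 20 methyl (2S)-2-[(3S,6S)-6-methyl-6-[(3E)-4-methyl-6-(2,6,6-trimethylcyclohex-1-en-1-yl)hex-3-en-1-yl]-1,2-dioxan-3-yl]propanoate, via allyl ylide 18 (not isolated), via 1,3-diene 19 (not isolated)
Conditions: 17 (1.1 equiv), KHMDS (1.0 equiv), THF, −78 °C; then 12, −78 → 0 °C; then 2-nitrobenzenesulfonylhydrazide (NBSH, excess), Et3N, rt
Reagents that add atoms: none
Why: KHMDS converts 17 into the semi‑stabilised allyl ylide 18, which adds to the formyl carbon of 12; collapse of the oxaphosphetane expels Ph3P=O and makes the new C–C bond as a C=C (diene 19, 1E/1Z mixture), and diimide generated in the same flask from NBSH/Et3N then transfers H2 to that olefin through a concerted six‑membered transition state, so both geometric isomers converge on the one saturated CH2–CH2 link. The closest known reaction types are Wittig olefinations of α‑peroxy aldehydes with phosphorus ylides and diimide saturation of olefins in cyclic peroxides, whose O–O bonds are inert to N2H2. No ring is closed and no stereocentre is created; C6 carries no hydrogen and the ylide is too weakly basic to enolise the ester, so C2, C3 and C6 should be retained and retro‑oxa‑Michael or Kornblum–DeLaMare opening avoided. The step needs α‑ rather than γ‑attack of the allyl ylide with retention of the 2E trisubstituted olefin, which low‑temperature generation and immediate use of the Ph3P ylide should secure. It also needs saturation of the new olefin only, which its being the sole 1,2‑disubstituted double bond should secure, since diimide reacts far more slowly with tri‑ and tetrasubstituted olefins.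

**Compound list**

1 | geranyl acetate, (2E)-3,7-dimethylocta-2,6-dien-1-yl acetate | CC(=O)OC/C=C(\C)CCC=C(C)C | starting material
2 | (2E)-3-methyl-6-oxohex-2-en-1-yl acetate | CC(=O)OC/C=C(\C)CCC=O | intermediate
3 | (2E,6R,7R)-6-hydroxy-3,7-dimethylnona-2,8-dien-1-yl acetate | CC(=O)OC/C=C(\C)CC[C@@H](O)[C@H](C)C=C | intermediate
4 | (2E,6R,7R)-6-(methanesulfonyloxy)-3,7-dimethylnona-2,8-dien-1-yl acetate | CC(=O)OC/C=C(\C)CC[C@@H](OS(C)(=O)=O)[C@H](C)C=C | intermediate
5 | (3R,4R,7E)-9-hydroxy-3,7-dimethylnona-1,7-dien-4-yl methanesulfonate | OC/C=C(\C)CC[C@@H](OS(C)(=O)=O)[C@H](C)C=C | intermediate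
6 | (3R,4R)-6-[(2S,3S)-3-(hydroxymethyl)-2-methyloxiran-2-yl]-3-methylhex-1-en-4-yl methanesulfonate | OC[C@@H]1O[C@@]1(C)CC[C@@H](OS(C)(=O)=O)[C@H](C)C=C | intermediate
7 | (3R,4R,7R,8S)-7-hydroperoxy-8,9-dihydroxy-3,7-dimethylnon-1-en-4-yl methanesulfonate | OC[C@H](O)[C@@](OO)(C)CC[C@@H](OS(C)(=O)=O)[C@H](C)C=C | intermediate
8 | (1S)-1-{(3R,6S)-6-[(2R)-but-3-en-2-yl]-3-methyl-1,2-dioxan-3-yl}ethane-1,2-diol | OC[C@H](O)[C@@]1(C)CC[C@@H]([C@H](C)C=C)OO1 | intermediate
9 | (2S)-2-{(3S,6R)-6-[(1S)-1,2-dihydroxyethyl]-6-methyl-1,2-dioxan-3-yl}propanal | OC[C@H](O)[C@@]1(C)CC[C@@H]([C@H](C)C=O)OO1 | intermediate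
10 | (2S)-2-{(3S,6R)-6-[(1S)-1,2-dihydroxyethyl]-6-methyl-1,2-dioxan-3-yl}propanoic acid | OC[C@H](O)[C@@]1(C)CC[C@@H]([C@H](C)C(O)=O)OO1 | intermediate
11 | methyl (2S)-2-{(3S,6R)-6-[(1S)-1,2-dihydroxyethyl]-6-methyl-1,2-dioxan-3-yl}propanoate | COC(=O)[C@@H](C)[C@@H]1CC[C@](C)([C@@H](O)CO)OO1 | intermediate
12 | methyl (2S)-2-[(3S,6R)-6-formyl-6-methyl-1,2-dioxan-3-yl]propanoate | COC(=O)[C@@H](C)[C@@H]1CC[C@](C)(C=O)OO1 | intermediate
13 | dihydro-β-ionone, 4-(2,6,6-trimethylcyclohex-1-en-1-yl)butan-2-one | CC(=O)CCC1=C(C)CCCC1(C)C | starting material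
14 | ethyl (2E)-3-methyl-5-(2,6,6-trimethylcyclohex-1-en-1-yl)pent-2-enoate | CCOC(=O)/C=C(\C)CCC1=C(C)CCCC1(C)C | intermediate
15 | (2E)-3-methyl-5-(2,6,6-trimethylcyclohex-1-en-1-yl)pent-2-en-1-ol | OC/C=C(\C)CCC1=C(C)CCCC1(C)C | intermediate
16 | 2-[(3E)-5-bromo-3-methylpent-3-en-1-yl]-1,3,3-trimethylcyclohex-1-ene | BrC/C=C(\C)CCC1=C(C)CCCC1(C)C | intermediate
17 | [(2E)-3-methyl-5-(2,6,6-trimethylcyclohex-1-en-1-yl)pent-2-en-1-yl]triphenylphosphonium bromide | [Br-].C(/C=C(\C)CCC1=C(C)CCCC1(C)C)[P+](c1ccccc1)(c1ccccc1)c1ccccc1 | intermediate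
18 | triphenylphosphonium (2E)-3-methyl-5-(2,6,6-trimethylcyclohex-1-en-1-yl)pent-2-en-1-ylide | [CH-](/C=C(\C)CCC1=C(C)CCCC1(C)C)[P+](c1ccccc1)(c1ccccc1)c1ccccc1 | intermediate
19 | methyl (2S)-2-{(3S,6R)-6-methyl-6-[(3E)-4-methyl-6-(2,6,6-trimethylcyclohex-1-en-1-yl)hexa-1,3-dien-1-yl]-1,2-dioxan-3-yl}propanoate (1E/1Z mixture) | COC(=O)[C@@H](C)[C@@H]1CC[C@](C)(C=C/C=C(\C)CCC2=C(C)CCCC2(C)C)OO1 | intermediate
20 | methyl (2S)-2-[(3S,6S)-6-methyl-6-[(3E)-4-methyl-6-(2,6,6-trimethylcyclohex-1-en-1-yl)hex-3-en-1-yl]-1,2-dioxan-3-yl]propanoate | COC(=O)[C@@H](C)[C@@H]1CC[C@](C)(CC/C=C(\C)CCC2=C(C)CCCC2(C)C)OO1 | target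

**Step count and risks**

Total steps: 15. Longest linear sequence: 11 (steps 1–10, then step 15).

The three steps most likely to fail:

**Step 7 (peroxide ring closure).** Three processes may compete with the 6‑exo‑tet displacement: E2 loss of the mesylate toward the allylic C–H, O‑alkylation by the neighbouring alkoxide to give a tetrahydropyran, and base‑induced fragmentation of the β‑hydroxy hydroperoxide. The fallback closes the ring by conjugate addition instead of substitution. It sets out from 2 and comes back at 11.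
- Aldehyde 2 is olefinated with methyl 2-(triphenyl-λ5-phosphanylidene)propanoate (CH2Cl2, rt) to methyl (2E,6E)-8-acetoxy-2,6-dimethylocta-2,6-dienoate F1.
- Methanolysis (K2CO3, MeOH) gives methyl (2E,6E)-8-hydroxy-2,6-dimethylocta-2,6-dienoate F2.
- Sharpless epoxidation with L-(+)-diethyl tartrate gives methyl (2E)-5-[(2S,3S)-3-(hydroxymethyl)-2-methyloxiran-2-yl]-2-methylpent-2-enoate F3.
- Perhydrolysis as in step 6 gives methyl (2E,6R,7S)-6-hydroperoxy-7,8-dihydroxy-2,6-dimethyloct-2-enoate F4.
- Et2NH (cat.) in CF3CH2OH should induce the 6‑exo‑trig oxa‑Michael addition of the hydroperoxide to the enoate, giving 11.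
- C6 is still set by the epoxide, but C2 and C3 are not controlled, so 11 would have to be separated from its C2/C3 diastereomers by chromatography.

**Step 6 (perhydrolysis).** Partial ionisation at the tertiary carbon would erode the C6 configuration; attack at the secondary epoxide carbon or rearrangement of the epoxide to a carbonyl compound may also occur. The fallback reverses the order of the two C–O bond formations, so that the tertiary centre is attacked intramolecularly. It sets out from 6 and comes back at 8.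
- The secondary mesylate of 6 is displaced with alkaline hydrogen peroxide (KOH, 30% H2O2, MeOH, 0 °C → rt, inversion at C3) to give [(2S,3S)-3-[(3S,4R)-3-hydroperoxy-4-methylhex-5-en-1-yl]-3-methyloxiran-2-yl]methanol F5.
- Camphorsulfonic acid (cat.) in CH2Cl2 should then trigger 6‑exo opening of the epoxide at its tertiary carbon by the tethered hydroperoxide (inversion at C6), giving 8.

**Step 15 (union and saturation).** Three processes may intrude: E/Z scrambling of the trisubstituted olefin at the ylide stage, diimide reducing the trisubstituted olefin as well (or leaving diene unreduced), and base‑triggered opening of the peroxide. The fallback uses a configurationally firmer carbanion, isolates the diene and saturates it under catalyst control. It sets out from 16 and 12 and comes back at 20.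
- Bromide 16 is heated with triethyl phosphite (Arbuzov reaction) to give diethyl [(2E)-3-methyl-5-(2,6,6-trimethylcyclohex-1-en-1-yl)pent-2-en-1-yl]phosphonate F6.
- Its sodium salt (NaHMDS, THF, −78 °C) is condensed with 12 in a Horner–Wadsworth–Emmons reaction, and diene 19 is isolated.
- Hydrogenation of 19 with Wilkinson's catalyst (RhCl(PPh3)3, H2, benzene–EtOH) should give 20, because this catalyst does not touch tri‑ or tetrasubstituted olefins. Survival of the O–O bond under these conditions would need to be checked on a model first.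

**Further compounds**

F1 | step 7 | methyl (2E,6E)-8-acetoxy-2,6-dimethylocta-2,6-dienoate | COC(=O)/C(C)=C/CC/C(C)=C/COC(C)=O
F2 | step 7 | methyl (2E,6E)-8-hydroxy-2,6-dimethylocta-2,6-dienoate | COC(=O)/C(C)=C/CC/C(C)=C/CO
F3 | step 7 | methyl (2E)-5-[(2S,3S)-3-(hydroxymethyl)-2-methyloxiran-2-yl]-2-methylpent-2-enoate | COC(=O)/C(C)=C/CC[C@]1(C)O[C@H]1CO
F4 | step 7 | methyl (2E,6R,7S)-6-hydroperoxy-7,8-dihydroxy-2,6-dimethyloct-2-enoate | COC(=O)/C(C)=C/CC[C@@](C)(OO)[C@@H](O)CO
F5 | step 6 | [(2S,3S)-3-[(3S,4R)-3-hydroperoxy-4-methylhex-5-en-1-yl]-3-methyloxiran-2-yl]methanol | OC[C@@H]1O[C@@]1(C)CC[C@H](OO)[C@H](C)C=C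
F6 | step 15 | diethyl [(2E)-3-methyl-5-(2,6,6-trimethylcyclohex-1-en-1-yl)pent-2-en-1-yl]phosphonate | CCOP(=O)(C/C=C(\C)CCC1=C(C)CCCC1(C)C)OCC
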